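## Retrosynthetic overview

1. The aryl ether C–O bond comes from a Mitsunobu coupling of purchased umbelliferone with a primary cyclopentylmethanol. The coumarin is never built.
2. The isobutenyl group and the propanoic acid chain are cis on adjacent carbons. They come from a Wittig reaction and an ozonolysis of the Δ4 silyl enol ether of a cis-hydrindan-5-one, so the six-membered ring is a sacrificial tether.
3. The trans CH2O/CH3 pair comes from conjugate reduction of a tetrasubstituted C1=C2 enoate. That enoate is made from the C1 ketone by methylation, triflation and carbonylation.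
4. The cis-hydrindanedione comes from hydrogenation of (R)-Hajos–Parrish ketone, which supplies the quaternary centre.
5. Ring order: both carbocycles arrive together in compound 1. No ring is constructed, and the cyclohexane is opened in step 9.

Assumption: (R)-(−)-Hajos–Parrish ketone is purchasable. If it is not, it takes 2 extra steps from 2-methylcyclopentane-1,3-dione and methyl vinyl ketone with D-proline.

## Route

**Step 1**
- Reactants: 1, (R)-Hajos–Parrish ketone
- Product: 2, (3aS,7aR)-7a-methylhexahydro-1H-indene-1,5(4H)-dione (cis-fused)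
- Conditions: H2 (1 atm), 10% Pd/C, EtOAc, rt
- Reagents that add atoms: none
- Why: In this heterogeneous catalytic hydrogenation, 7a-methylhydrinden-5-ones take up H at C3a on the face of the angular methyl, which gives the cis-hydrindane and sets the future isobutenyl carbon.

**Step 2**
- Reactants: 2
- Product: 3, (3aS,7aR)-7a-methyl-5-(triisopropylsilyloxy)-2,3,3a,6,7,7a-hexahydro-1H-inden-1-one
- Conditions: TIPSOTf (1.05 equiv), Et3N, CH2Cl2, −78 °C to rt
- Reagents that add atoms: TIPSOTf, CC(C)[Si](C(C)C)(C(C)C)OS(=O)(=O)C(F)(F)F
- Why: Soft enolisation to a silyl enol ether touches only the unhindered C5 ketone, because the C1 ketone is neopentyl; under equilibrating conditions the Δ4 isomer is favoured, since it keeps the ring-fusion torsion small (the same bias as 5β-3-ketosteroids giving Δ3 enol derivatives).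

**Step 3**
- Reactants: 3
- Product: 4, the 2-methyl ketone (C2 epimer mixture, which does not matter)
- Conditions: LDA, THF, −78 °C; MeI, −78 to 0 °C
- Reagents that add atoms: iodomethane, CI
- Why: This is an enolate alkylation, and C2 is the only enolisable position because C7a is quaternary; the new centre is erased in step 4.

**Step 4**
- Reactants: 4
- Product: 5, (3aS,7aR)-2,7a-dimethyl-5-(TIPSO)-3a,6,7,7a-tetrahydro-3H-inden-1-yl triflate
- Conditions: KHMDS, THF, −78 to 0 °C; PhNTf2
- Reagents that add atoms: PhNTf2, O=S(=O)(N(c1ccccc1)S(=O)(=O)C(F)(F)F)C(F)(F)F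
- Why: In this enol triflate formation only the C1=C2 enolate can form, so the tetrasubstituted triflate is a single regioisomer.

**Step 5**
- Reactants: 5
- Product: 6, methyl (3aS,7aR)-2,7a-dimethyl-5-(TIPSO)-3a,6,7,7a-tetrahydro-3H-indene-1-carboxylate
- Conditions: Pd(OAc)2, dppf, CO (1 atm), Et3N, MeOH/DMF, 60 °C
- Reagents that add atoms: carbon monoxide, [C-]#[O+]; methanol, CO
- Why: Pd-catalysed methoxycarbonylation of a vinyl triflate is the standard way to turn a 17-ketosteroid into a Δ16-17-carboxylate, and the TIPS enol ether tolerates Et3N/MeOH.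

**Step 6**
- Reactants: 6
- Product: 7, methyl (1R,2S,3aS,7aR)-2,7a-dimethyl-5-(TIPSO)-2,3,3a,6,7,7a-hexahydro-1H-indene-1-carboxylate
- Conditions: DIBAL-H, MeCu (CuI/MeLi), THF–HMPA, −50 °C; NH4Cl; then NaOMe, MeOH, rt
- Reagents that add atoms: none
- Why: In this Cu–H conjugate reduction (Tsuda–Saegusa), hydride reaches C2 from the convex face (the C3a-H side), which puts the methyl on the concave face (2S); protonation and NaOMe equilibration then place the ester trans to that methyl on the exo face (1R).

**Step 7**
- Reactants: 7
- Product: 8, [(1R,2S,3aS,7aR)-2,7a-dimethyl-5-(TIPSO)-2,3,3a,6,7,7a-hexahydro-1H-inden-1-yl]methanol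
- Conditions: LiAlH4, Et2O, 0 °C to rt; Fieser work-up
- Reagents that add atoms: none
- Why: This is a hydride reduction of the ester; the silyl enol ether masks the ketone and no stereocentre is touched.

**Step 8**
- Reactants: 8; 9, umbelliferone (7-hydroxycoumarin)
- Product: 10, 7-{[(1R,2S,3aS,7aR)-2,7a-dimethyl-5-(TIPSO)-2,3,3a,6,7,7a-hexahydro-1H-inden-1-yl]methoxy}-2H-chromen-2-one
- Conditions: PPh3, DIAD, THF, 0 to 40 °C
- Reagents that add atoms: none (all new atoms come from 9)
- Why: In this Mitsunobu etherification the phenol (pKa about 8) displaces the activated primary alcohol, whose β-carbon is CH rather than quaternary; the conditions are neutral and spare the enol ether.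

**Step 9**
- Reactants: 10
- Product: 11, 3-[(1S,2R,3S,5R)-5-formyl-1,3-dimethyl-2-{[(2-oxo-2H-chromen-7-yl)oxy]methyl}cyclopentyl]propanoic acid
- Conditions: O3 (1 equiv, Sudan Red end-point), CH2Cl2, −78 °C; Me2S; then AcOH/THF/H2O, rt
- Reagents that add atoms: ozone, [O-][O+]=O
- Why: In the ozonolysis of a silyl enol ether, the electron-rich C4=C5 bond reacts far faster than the electron-poor coumarin C3=C4 bond; the products are C4HO and a silyl ester that hydrolyses to the acid, and both new chains stay cis.

**Step 10**
- Reactants: 11; 12, isopropyltriphenylphosphonium iodide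
- Product: 13, ferulsinaic acid
- Conditions: 12 (2.3 equiv), KHMDS (2.2 equiv), THF, 0 °C; add 11 at −78 °C, warm to 0 °C; aqueous citric acid
- Reagents that add atoms: none (the CMe2 unit comes from 12)
- Why: In this Wittig olefination the first equivalent of ylide only deprotonates CO2H; the second attacks the aldehyde at low temperature, faster than it enolises the aldehyde or adds to the coumarin, so C5 keeps its configuration.

## Compound list

| No. | Name | SMILES | Role |
|---|---|---|---|
| 1 | (R)-Hajos–Parrish ketone | `C[C@@]12CCC(=O)C=C1CCC2=O` | starting material |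
| 2 | cis-dione | `C[C@@]12CCC(=O)C[C@@H]1CCC2=O` | intermediate |
| 3 | Δ4 TIPS enol ether ketone | `C[C@@]12CCC(O[Si](C(C)C)(C(C)C)C(C)C)=C[C@@H]1CCC2=O` | intermediate |
| 4 | 2-methyl ketone (C2 mixture) | `C[C@@]12CCC(O[Si](C(C)C)(C(C)C)C(C)C)=C[C@@H]1CC(C)C2=O` | intermediate |
| 5 | enol triflate | `C[C@@]12CCC(O[Si](C(C)C)(C(C)C)C(C)C)=C[C@@H]1CC(C)=C2OS(=O)(=O)C(F)(F)F` | intermediate |
| 6 | tetrasubstituted enoate | `C[C@@]12CCC(O[Si](C(C)C)(C(C)C)C(C)C)=C[C@@H]1CC(C)=C2C(=O)OC` | intermediate |
| 7 | trans ester | `C[C@@]12CCC(O[Si](C(C)C)(C(C)C)C(C)C)=C[C@@H]1C[C@H](C)[C@H]2C(=O)OC` | intermediate |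
| 8 | primary alcohol | `C[C@@]12CCC(O[Si](C(C)C)(C(C)C)C(C)C)=C[C@@H]1C[C@H](C)[C@H]2CO` | intermediate |
| 9 | umbelliferone | `Oc1ccc2ccc(=O)oc2c1` | starting material |
| 10 | coumarin ether | `C[C@@]12CCC(O[Si](C(C)C)(C(C)C)C(C)C)=C[C@@H]1C[C@H](C)[C@H]2COc3ccc4ccc(=O)oc4c3` | intermediate |
| 11 | aldehyde acid | `O=C[C@@H]1C[C@H](C)[C@@H](COc2ccc3ccc(=O)oc3c2)[C@]1(C)CCC(=O)O` | intermediate |
| 12 | isopropyltriphenylphosphonium iodide | `CC(C)[P+](c1ccccc1)(c1ccccc1)c1ccccc1.[I-]` | starting material |
| 13 | ferulsinaic acid | `CC(C)=C[C@@H]1C[C@H](C)[C@@H](COc2ccc3ccc(=O)oc3c2)[C@]1(C)CCC(=O)O` | target |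

## Summary

- Total steps: 10
- Longest linear sequence: 10 (from compound 1)

**Steps most likely to fail**

1. **Step 6.** The tetrasubstituted enoate may be unreactive, and the facial selectivity may be poor. Fallback: deconjugate 6 (LDA/HMPA, then an AcOH quench) to the 2-methylene β,γ-unsaturated ester. Hydrogenate that 1,1-disubstituted alkene with RhCl(PPh3)3 from the convex face, then equilibrate C1 with NaOMe.
2. **Step 2.** The Δ4/Δ5 regioselectivity may be low. Fallback: do not enolise the ketone at all. Instead generate the C4 enolate regiospecifically from enone 1 by ligand-controlled CuH 1,4-reduction (DTBM-SEGPHOS·CuH/PMHS, with the ligand enantiomer chosen for cis delivery) and trap it with TIPSOTf.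
3. **Step 10.** The ylide may react with the coumarin or the free acid, or the aldehyde may epimerise. Fallback: reorder the endgame so the ylide never meets the coumarin. Ozonise alcohol 8, esterify with TMSCHN2 and run the Wittig reaction. Then do the Mitsunobu coupling with 9 and finish with LiOH followed by H3O+, where the coumarin relactonises on acidification. This adds 2 steps.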